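## The problem

Compound 21 is a linear chain of five oxygenated benzene rings held together by four diaryl ether bridges and nothing else. With the rings lettered A (the 2,4,6-trihydroxyphenyl end) to E (the 3,4,5-trihydroxyphenoxy end), every bridge runs from an oxygen flanked by two oxygen-bearing carbons (on C1 of ring A, on C4 of rings B, C and D) to the unencumbered C1 of the next ring. There is no stereocentre and no other element of chirality, so nothing has to be controlled in that respect. The difficulty is regiochemical (which oxygen of each ring is the bridge) and practical. Each bridging oxygen is di-ortho-substituted and every ring is electron-rich, the least favourable case for metal-mediated aryl ether formation, and the reaction must be repeated on an ever larger phenol. The free compound carries twelve phenolic hydroxyls, including a phloroglucinol-type ring A and a pyrogallol-type ring E, and is readily oxidised in air, above all under basic conditions. The hydroxyls therefore have to travel masked by small groups and be released together in one acidic, non-oxidising operation at the very end. The opening for a ring-forming key step lies in ring E: the ring D oxygen sits on C1, a hydroxyl sits para to it on C4, and C3 and C5 both carry oxygen. That is the para-oxygenated phenol that a chromium carbene, an alkyne and carbon monoxide assemble when the carbene carbon already bears the aryloxy group.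

## Retrosynthesis

21 from 20. The ten O–alkyl bonds are cut: nine O–CH3 bonds on rings A to D and the O–CH2CH3 bond on C5 of ring E. Methyl is preferred to benzyl for the permanent groups because it adds least to the crowding around the bridge oxygens and survives every step before the last. The ethyl group is simply what the ring E building block brings with it and falls in the same operation. The forward reaction has to cleave ten alkyl aryl ethers and leave four diaryl ethers untouched.

20 from 19. The C3–O bond of ring E is traced back to a C3–B bond. Boron is chosen because alkynylboronates are competent partners in chromium-mediated benzannulation and a C–B bond is turned into C–OH under mild, nearly neutral conditions. An ynol ether would bring the oxygen directly but inserts with less reliable regiochemistry, and a silyl group would need a much harsher oxidation. The forward reaction must oxidise at boron without attacking the catechol it creates.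

19 from 16 and 17. Three ring bonds of ring E are cut: C1–C2, C3–C4 and C4–C5. Ring E falls apart into the carbene carbon with its two-carbon ethoxyvinyl arm (C1, C6, C5), the two alkyne carbons of 17 (C2, C3) and one CO ligand of 16 (C4 with its hydroxyl oxygen). The obvious neighbouring cut is the ring D oxygen to C1 bond, a fourth copper coupling of 9 with a ready-made ring E halide, and it is shorter. The benzannulation is preferred here for two reasons. First, the last and most demanding ether bond is then formed in step 9, by attack of the phenol on a strongly electrophilic carbene carbon at low temperature, not at copper at 100 °C on the largest phenol of the series. Second, ring E arrives with its three oxygen positions differentiated (boron on C3, free hydroxyl on C4, ethyl ether on C5). The precursor is simpler by one aromatic ring. The forward reaction must insert the alkyne with the unsubstituted carbon toward the carbene carbon, incorporate CO instead of closing a five-membered ring, and leave the aryloxy and boryl groups in place. Decomplexation of the primary arene complex 18 finishes the step.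

16 from 9 and 14. The bond between the ring D oxygen and the carbene carbon is cut. Direct O-alkylation of an acylchromate, the usual Fischer route, cannot deliver an aryl group. The acylchromate 14 is therefore activated as the acetoxycarbene 15, and the phenol 9 displaces acetate at the carbene carbon. This separates the three-carbon organometallic piece from the whole tetramer. The forward reaction needs the phenol to attack the carbene carbon of 15 and not the acetyl carbonyl or the β-carbon of the ethoxyvinyl group.

14 from 10 and 11. The bond between the acyl carbon, a former CO ligand of 11, and the vinyl carbon is cut. The vinyl nucleophile is (Z)-2-ethoxyvinyllithium 12, made from the commercial bromide 10. Its addition to 11 gives the lithium acylchromate 13, which is exchanged to the storable tetramethylammonium salt 14. The forward reaction asks for bromine–lithium exchange with retention of the Z geometry.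

9 from 8, 7 and 2; 7 from 6, 5 and 2; 5 from 4, 3 and 2. Each cycle cuts one benzyl O–CH2 bond (8 to 9, 6 to 7, 4 to 5) and one bond between a hindered phenol oxygen and C1 of the next ring (7 + 2 to 8, 5 + 2 to 6, 3 + 2 to 4). A convergent union of two dimers would need a building block that is phenol and aryl bromide at once and would couple with itself. Linear iteration with the single monomer 2 avoids this, and every intermediate is one defined compound. Each cycle removes one ring. The forward coupling is a copper-catalysed etherification of a di-ortho-methoxy phenol with an electron-rich aryl bromide, and the benzyl ether must survive it and then be the only group that hydrogenolysis removes.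

2 from 1. The benzyl O–CH2 bond is cut, which leads back to commercial 1. The other purchased materials are 3, 10, 11 and 17.

## Roads not taken

Alternative 1: The ten ring C–O bonds ortho to the bridging oxygens are traced back to ten formyl groups. The four bridges are made by nucleophilic aromatic substitution, each displacing a fluoride that lies between two formyl groups with the unhindered phenoxide of the next ring. This gives the decaaldehyde A2, which a peracid converts into the decaformate A1 by tenfold aryl migration (Dakin/Baeyer–Villiger oxidation). Formate hydrolysis and hydrogenolysis of the two terminal benzyl ethers would finish the synthesis. In ether formation this road is better than the chosen plan. The crowded position is the electrophile, doubly activated, and the nucleophile is an unhindered phenoxide, so no copper coupling of a di-ortho-substituted phenol is needed. The weak point is the oxidation. Every ring of A2 carries two electron-withdrawing formyl groups, and the ortho donor is an aryloxy group, a weaker donor than hydroxyl or alkoxy. Hydride migration to carboxylic acids therefore competes with aryl migration at each of ten sites, and a single failure gives a by-product almost inseparable from A1. The chosen plan also ends with a tenfold operation, but ether cleavage by a boron trihalide has no competing pathway at the individual site. What the chosen plan sets against the easier ether formation is that every intermediate is one compound reached by a reaction with a single outcome per site.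

Alternative 2: All four bridges are cut at once. Anodic oxidation of the capping phenol 3 together with four equivalents of syringic acid A4 is meant to join each hindered phenoxyl oxygen to the carboxyl-bearing carbon of a syringate radical with decarboxylation. This would give the undeca-O-methyl pentamer A3 in one pot, and one global demethylation would then complete the synthesis. In step economy this road is far better: two steps from a commodity acid against twelve. Oxidative decarboxylative C–O coupling of 4-hydroxy-3,5-disubstituted benzoic acids is also a known way to poly(phenylene oxide) chains. Its weakness for this target is control of chain length. The coupling is a step-growth radical process, the phenolic end of every oligomer, A3 included, is itself oxidisable and keeps growing, and the electron-rich cap 3 is the most easily oxidised species present and can be diverted to quinones. A statistical series of homologues would have to be separated, with neighbours differing by one ring out of five or six. If that separation were practical, this road would win outright. The chosen plan sets against it that each bridge is made once, at a named position, on a single substrate.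

Alternative 3: Ring C is cut at C3–C4 and traced back to the pyranone A6, a 4-aryloxy-6-(aryloxymethyl)-2-pyranone derived from triacetic acid lactone A7. The aryloxy group on C4 of the pyranone comes from the A–B phenol 5, and the aryloxymethyl group comes from the D–E phenol A8. Magnesium methoxide (Mg(OMe)2) in methanol is meant to open the lactone to a keto ester, whose aryloxymethyl carbon then closes onto the ester carbon by Claisen condensation. Aromatisation would give A5 with the two ring C hydroxyls free. The attraction is convergence (A–B plus C plus D–E) and the fact that both bonds to ring C oxygen are made by substitution on a small heterocycle instead of by metal coupling. The weak points are mechanistic. The 4-aryloxy group of A6 is a vinylogous aryl ester, and methoxide can add at C4 and expel the A–B phenoxide. The opened keto ester can simply relactonise. The Claisen closure needs the carbanion at the aryloxy-substituted carbon, which is less acidic than the methylene between the ketone and the enol ether. Two further diaryl ethers (in 5 and in A8) still have to be made by copper coupling, so the saving over the chosen plan is one coupling at most. The chosen plan closes its ring under neutral conditions at the chain end, where no base-labile aryloxy group is exposed. Alternative 3 is better in convergence, and the chosen plan pays for its linearity with a longest sequence of eleven steps.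

Key step: step 10

Remark: In the SMILES the chromium carbonyl ligands are written as Cr=C=O. The arene complex 18 is written with its Cr(CO)3 fragment as a separate component, because SMILES has no notation for η6 bonding. Compounds 1, 3, 10, 11 and 17 are taken as purchased.

Step 1
Reactants: 1 4-bromo-2,6-dimethoxyphenol
Product: 2 2-(benzyloxy)-5-bromo-1,3-dimethoxybenzene
Conditions: BnBr, K2CO3, DMF, 60 °C
Reagents that add atoms: benzyl bromide, BrCc1ccccc1
Why: Williamson etherification of a phenoxide with an unhindered benzylic bromide, which the two ortho methoxy groups slow but do not prevent; benzyl is the one group in the route that hydrogenolysis removes while methyl and diaryl ethers stay.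

Step 2
Reactants: 3 2,4,6-trimethoxyphenol; 2 2-(benzyloxy)-5-bromo-1,3-dimethoxybenzene
Product: 4 2-(benzyloxy)-1,3-dimethoxy-5-(2,4,6-trimethoxyphenoxy)benzene (A–B benzyl ether)
Conditions: CuI (10 mol%), picolinic acid (20 mol%), K3PO4, DMSO, 100 °C, Ar
Reagents that add atoms: none
Why: Ullmann-type copper-catalysed diaryl ether synthesis with the picolinic acid ligand system, which is established for di-ortho-substituted phenols and electron-rich aryl bromides; 2 carries one halogen, so only one ether can form, and exclusion of air keeps the electron-rich phenoxide from oxidising.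

Step 3
Reactants: 4 A–B benzyl ether
Product: 5 2,6-dimethoxy-4-(2,4,6-trimethoxyphenoxy)phenol (A–B phenol)
Conditions: H2 (1 atm), 10% Pd/C, EtOAc–MeOH, rt
Reagents that add atoms: none
Why: Hydrogenolysis of a benzyl aryl ether over palladium; methyl aryl and diaryl ethers are inert, so only the hydroxyl needed for the next coupling is released.

Step 4
Reactants: 5 A–B phenol; 2 2-(benzyloxy)-5-bromo-1,3-dimethoxybenzene
Product: 6 2-(benzyloxy)-5-[2,6-dimethoxy-4-(2,4,6-trimethoxyphenoxy)phenoxy]-1,3-dimethoxybenzene (A–B–C benzyl ether)
Conditions: CuI (10 mol%), picolinic acid (20 mol%), K3PO4, DMSO, 100 °C, Ar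
Reagents that add atoms: none
Why: Second Ullmann-type etherification; the reacting phenol has the same local environment (hydroxyl between two methoxy groups, para oxygen) as 3, so the same catalyst system should apply.

Step 5
Reactants: 6 A–B–C benzyl ether
Product: 7 4-[2,6-dimethoxy-4-(2,4,6-trimethoxyphenoxy)phenoxy]-2,6-dimethoxyphenol (A–B–C phenol)
Conditions: H2 (1 atm), 10% Pd/C, EtOAc–MeOH, rt
Reagents that add atoms: none
Why: Benzyl ether hydrogenolysis as in step 3; no other group in 6 is reducible under these conditions.

Step 6
Reactants: 7 A–B–C phenol; 2 2-(benzyloxy)-5-bromo-1,3-dimethoxybenzene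
Product: 8 2-(benzyloxy)-5-{4-[2,6-dimethoxy-4-(2,4,6-trimethoxyphenoxy)phenoxy]-2,6-dimethoxyphenoxy}-1,3-dimethoxybenzene (A–B–C–D benzyl ether)
Conditions: CuI (20 mol%), picolinic acid (40 mol%), K3PO4, DMSO, 100 °C, Ar
Reagents that add atoms: none
Why: Third Ullmann-type etherification with the same local steric and electronic situation at the reacting oxygen; the higher catalyst loading allows for the slower reaction of the larger, less soluble phenol.

Step 7
Reactants: 8 A–B–C–D benzyl ether
Product: 9 4-{4-[2,6-dimethoxy-4-(2,4,6-trimethoxyphenoxy)phenoxy]-2,6-dimethoxyphenoxy}-2,6-dimethoxyphenol (A–B–C–D phenol)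
Conditions: H2 (1 atm), 10% Pd/C, THF–MeOH, rt
Reagents that add atoms: none
Why: Benzyl ether hydrogenolysis as in steps 3 and 5; THF is added for solubility of the tetramer.

Step 8
Reactants: 10 (Z)-1-bromo-2-ethoxyethene; 11 chromium hexacarbonyl
Product: 14 tetramethylammonium pentacarbonyl[(Z)-3-ethoxyprop-2-enoyl]chromate, via (Z)-2-ethoxyvinyllithium 12 (not isolated), via lithium pentacarbonyl[(Z)-3-ethoxyprop-2-enoyl]chromate 13 (not isolated)
Conditions: n-BuLi, THF, −78 °C; Cr(CO)6, THF, −78 to 0 °C; Me4NBr, H2O, 0 °C
Reagents that add atoms: tetramethylammonium bromide, C[N+](C)(C)C.[Br-]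
Why: First half of the Fischer carbene synthesis: bromine–lithium exchange proceeds with retention at the sp2 carbon and gives the cis-alkoxyvinyllithium, stabilised by coordination of the ethoxy oxygen to lithium, which adds to a CO ligand of Cr(CO)6; cation exchange gives the storable tetramethylammonium acylchromate.

Step 9
Reactants: 14 tetramethylammonium pentacarbonyl[(Z)-3-ethoxyprop-2-enoyl]chromate; 9 A–B–C–D phenol
Product: 16 pentacarbonyl{[(Z)-2-ethoxyethenyl](aryloxy)carbene}chromium in which the aryloxy group is 9 bound through its ring D oxygen, via pentacarbonyl[acetoxy((Z)-2-ethoxyethenyl)carbene]chromium 15 (not isolated)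
Conditions: AcBr, CH2Cl2, −40 °C; then 9, −40 to 0 °C, Ar; rapid filtration through silica under Ar
Reagents that add atoms: none
Why: O-acylation of the acylchromate gives the acyloxycarbene complex, and the neutral phenol then displaces acetate at the carbene carbon by addition–elimination, the standard way to place an alcohol or phenol that cannot serve as an alkylating agent on a Fischer carbene; the low temperature preserves the labile 15, and using the phenol in neutral form disfavours attack at the acetyl carbonyl.

Step 10
Reactants: 16 aryloxy(ethoxyvinyl)carbene complex; 17 2-ethynyl-4,4,5,5-tetramethyl-1,3,2-dioxaborolane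
Product: 19 nona-O-methyl pentamer whose ring E is 3-ethoxy-4-hydroxy-5-(4,4,5,5-tetramethyl-1,3,2-dioxaborolan-2-yl)phenoxy, via ring-E-bound tricarbonylchromium arene complex of the benzannulation product 18 (not isolated)
Conditions: 17 (excess), THF, 50 °C, Ar; then air, rt
Reagents that add atoms: none
Why: Dötz benzannulation. Thermal loss of one CO ligand from 16 (the cis ethoxy oxygen can occupy the vacated site as a hemilabile donor) lets 17 coordinate to zerovalent chromium and insert into the Cr=C bond, so that the unsubstituted alkyne carbon becomes bonded to the former carbene carbon (C1–C2). A CO ligand then inserts at the new carbene carbon to give a chromium-bound dienylketene (C3–C4), and a thermal 6π electrocyclisation closes ring E by forming C4–C5; the cyclohexadienone tautomerises to the phenol by moving the C5 hydrogen to oxygen, and air strips the Cr(CO)3 fragment from 18. The closest known reactions are benzannulations of aryloxy(alkenyl)carbene chromium complexes with alkynes, used to make diaryl ethers, and of alkoxycarbene complexes with alkynylboronates. No stereocentre is formed. Two selectivities are needed: the regiochemistry of alkyne insertion, secured by the steric difference between the hydrogen-bearing and the boryl-bearing alkyne carbon (the larger end finishes next to the CO-derived carbon, the normal outcome for terminal alkynes), and carbonylative six-ring closure in preference to CO-free five-ring products. The latter is favoured for alkenyl carbenes, by the weakly donating aryloxy group that keeps the metal electron-poor, by an ether solvent in place of MeCN or DMF, and by an excess of alkyne. The bond from the ring D oxygen to C1 is carried through unchanged, so the last diaryl ether needs no coupling.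

Step 11
Reactants: 19 boryl phenol pentamer
Product: 20 nona-O-methyl pentamer whose ring E is 3-ethoxy-4,5-dihydroxyphenoxy
Conditions: NaBO3·4H2O, THF–H2O, 0 °C to rt, Ar; Na2S2O3 work-up
Reagents that add atoms: sodium perborate (NaBO3·4H2O, drawn as the peroxoborate dimer without water of crystallisation), [Na+].[Na+].O[B-]1(O)OO[B-](O)(O)OO1
Why: ipso-Oxidation of an arylboronic ester: the peroxide oxygen adds to boron, the aryl group migrates from boron to oxygen at the same ring position, and the borate ester hydrolyses to the phenol; perborate is mild and nearly neutral, which limits further oxidation of the catechol.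

Step 12
Reactants: 20 catechol pentamer
Product: 21 5-(4-{4-[2,6-dihydroxy-4-(2,4,6-trihydroxyphenoxy)phenoxy]-2,6-dihydroxyphenoxy}-2,6-dihydroxyphenoxy)benzene-1,2,3-triol (target)
Conditions: BBr3 (excess), CH2Cl2, −78 °C to rt; then MeOH, H2O, Ar
Reagents that add atoms: none
Why: Lewis acid cleavage of alkyl aryl ethers: boron coordinates each ether oxygen and bromide attacks the methyl or ethyl carbon (SN2), so only O–alkyl bonds break and the four diaryl ether bridges, which offer no sp3 carbon, stay; the acidic, non-oxidising medium suits the air-sensitive polyphenol.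

Compound list

1 | 4-bromo-2,6-dimethoxyphenol | COc1cc(Br)cc(OC)c1O | starting material
2 | 2-(benzyloxy)-5-bromo-1,3-dimethoxybenzene | COc1cc(Br)cc(OC)c1OCc1ccccc1 | intermediate
3 | 2,4,6-trimethoxyphenol | COc1cc(OC)c(O)c(OC)c1 | starting material
4 | 2-(benzyloxy)-1,3-dimethoxy-5-(2,4,6-trimethoxyphenoxy)benzene (A–B benzyl ether) | COc1cc(OC)c(Oc2cc(OC)c(OCc3ccccc3)c(OC)c2)c(OC)c1 | intermediate
5 | 2,6-dimethoxy-4-(2,4,6-trimethoxyphenoxy)phenol (A–B phenol) | COc1cc(OC)c(Oc2cc(OC)c(O)c(OC)c2)c(OC)c1 | intermediate
6 | 2-(benzyloxy)-5-[2,6-dimethoxy-4-(2,4,6-trimethoxyphenoxy)phenoxy]-1,3-dimethoxybenzene (A–B–C benzyl ether) | COc1cc(OC)c(Oc2cc(OC)c(Oc3cc(OC)c(OCc4ccccc4)c(OC)c3)c(OC)c2)c(OC)c1 | intermediate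
7 | 4-[2,6-dimethoxy-4-(2,4,6-trimethoxyphenoxy)phenoxy]-2,6-dimethoxyphenol (A–B–C phenol) | COc1cc(OC)c(Oc2cc(OC)c(Oc3cc(OC)c(O)c(OC)c3)c(OC)c2)c(OC)c1 | intermediate
8 | 2-(benzyloxy)-5-{4-[2,6-dimethoxy-4-(2,4,6-trimethoxyphenoxy)phenoxy]-2,6-dimethoxyphenoxy}-1,3-dimethoxybenzene (A–B–C–D benzyl ether) | COc1cc(OC)c(Oc2cc(OC)c(Oc3cc(OC)c(Oc4cc(OC)c(OCc5ccccc5)c(OC)c4)c(OC)c3)c(OC)c2)c(OC)c1 | intermediate
9 | 4-{4-[2,6-dimethoxy-4-(2,4,6-trimethoxyphenoxy)phenoxy]-2,6-dimethoxyphenoxy}-2,6-dimethoxyphenol (A–B–C–D phenol) | COc1cc(OC)c(Oc2cc(OC)c(Oc3cc(OC)c(Oc4cc(OC)c(O)c(OC)c4)c(OC)c3)c(OC)c2)c(OC)c1 | intermediate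
10 | (Z)-1-bromo-2-ethoxyethene | CCO/C=C\Br | starting material
11 | chromium hexacarbonyl, Cr(CO)6 | O=C=[Cr](=C=O)(=C=O)(=C=O)(=C=O)=C=O | starting material
12 | (Z)-2-ethoxyvinyllithium | CCO/C=C\[Li] | intermediate
13 | lithium pentacarbonyl[(Z)-3-ethoxyprop-2-enoyl]chromate | CCO/C=C\C([O-])=[Cr](=C=O)(=C=O)(=C=O)(=C=O)=C=O.[Li+] | intermediate
14 | tetramethylammonium pentacarbonyl[(Z)-3-ethoxyprop-2-enoyl]chromate | CCO/C=C\C([O-])=[Cr](=C=O)(=C=O)(=C=O)(=C=O)=C=O.C[N+](C)(C)C | intermediate
15 | pentacarbonyl[acetoxy((Z)-2-ethoxyethenyl)carbene]chromium | CCO/C=C\C(OC(C)=O)=[Cr](=C=O)(=C=O)(=C=O)(=C=O)=C=O | intermediate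
16 | pentacarbonyl{[(Z)-2-ethoxyethenyl](aryloxy)carbene}chromium, aryloxy being 9 bound through its ring D oxygen | COc1cc(OC)c(Oc2cc(OC)c(Oc3cc(OC)c(Oc4cc(OC)c(OC(/C=C\OCC)=[Cr](=C=O)(=C=O)(=C=O)(=C=O)=C=O)c(OC)c4)c(OC)c3)c(OC)c2)c(OC)c1 | intermediate
17 | 2-ethynyl-4,4,5,5-tetramethyl-1,3,2-dioxaborolane (ethynylboronic acid pinacol ester) | C#CB1OC(C)(C)C(C)(C)O1 | starting material
18 | tricarbonylchromium complex of 19, η6-bound at ring E | COc1cc(OC)c(Oc2cc(OC)c(Oc3cc(OC)c(Oc4cc(OC)c(Oc5cc(B6OC(C)(C)C(C)(C)O6)c(O)c(OCC)c5)c(OC)c4)c(OC)c3)c(OC)c2)c(OC)c1.O=C=[Cr](=C=O)=C=O | intermediate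
19 | nona-O-methyl pentamer with ring E as 3-ethoxy-4-hydroxy-5-(4,4,5,5-tetramethyl-1,3,2-dioxaborolan-2-yl)phenoxy | COc1cc(OC)c(Oc2cc(OC)c(Oc3cc(OC)c(Oc4cc(OC)c(Oc5cc(B6OC(C)(C)C(C)(C)O6)c(O)c(OCC)c5)c(OC)c4)c(OC)c3)c(OC)c2)c(OC)c1 | intermediate
20 | nona-O-methyl pentamer with ring E as 3-ethoxy-4,5-dihydroxyphenoxy | COc1cc(OC)c(Oc2cc(OC)c(Oc3cc(OC)c(Oc4cc(OC)c(Oc5cc(O)c(O)c(OCC)c5)c(OC)c4)c(OC)c3)c(OC)c2)c(OC)c1 | intermediate
21 | 5-(4-{4-[2,6-dihydroxy-4-(2,4,6-trihydroxyphenoxy)phenoxy]-2,6-dihydroxyphenoxy}-2,6-dihydroxyphenoxy)benzene-1,2,3-triol | Oc1cc(O)c(Oc2cc(O)c(Oc3cc(O)c(Oc4cc(O)c(Oc5cc(O)c(O)c(O)c5)c(O)c4)c(O)c3)c(O)c2)c(O)c1 | target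

Total step count: 12. Longest linear sequence: 11 steps (steps 1 to 7, then 9 to 12); step 8 is a one-step side branch.

Steps least certain to work

Step 10 (key step). The aryloxy carbene with an electron-donating ethoxy group on the vinyl arm is an untried combination. The most likely failures are slow CO loss from the push–pull stabilised complex, closure after alkyne insertion without CO uptake (five-ring products), loss of the aryloxy group by solvolysis with return of 9, and protodeboronation of the electron-rich product on work-up. The fallback gives up the ring construction, sets out from 9 and comes back to the route at 21. Compound 9 is coupled with commercial 5-bromo-1,2,3-trimethoxybenzene under the CuI/picolinic acid/K3PO4 conditions of step 6 to give the dodeca-O-methyl pentamer F1, and BBr3 as in step 12 converts F1 into 21.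

Step 9. The neutral, di-ortho-substituted phenol may attack the acetyl carbonyl of 15 (acetyl transfer, regenerating the acylchromate). It may also add at the β-carbon of the ethoxyvinyl group with displacement of ethoxide. Either way 9, the product of seven steps, would be consumed in hard-to-separate mixtures. The fallback moves the exchange and the benzannulation to the cheap monomer, sets out from 1 and 14 and comes back to the route at 21. Compound 14 is activated with AcBr as in step 9 and treated with an excess of 1 to give pentacarbonyl[(4-bromo-2,6-dimethoxyphenoxy)((Z)-2-ethoxyethenyl)carbene]chromium F2, a small complex that can be purified and made in quantity. Benzannulation with 17 as in step 10 gives 4-(4-bromo-2,6-dimethoxyphenoxy)-2-ethoxy-6-(4,4,5,5-tetramethyl-1,3,2-dioxaborolan-2-yl)phenol F3. NaBO3·4H2O gives 5-(4-bromo-2,6-dimethoxyphenoxy)-3-ethoxybenzene-1,2-diol F4, and MeI/K2CO3 in DMF gives 5-bromo-2-(3-ethoxy-4,5-dimethoxyphenoxy)-1,3-dimethoxybenzene F5. Copper-catalysed coupling of F5 with the A–B–C phenol 7 under the conditions of step 6 gives the undeca-O-methyl mono-O-ethyl pentamer F6, and BBr3 converts F6 into 21.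

Step 6 (and likewise steps 2 and 4). With a hindered, electron-rich phenoxide and an electron-rich bromide, C–O bond formation at copper may become slower than hydrodebromination of 2 and oxidative degradation of the phenoxide at 100 °C. The problem should grow with the size of the phenol. The fallback replaces the Ullmann coupling by an oxidative Chan–Lam–Evans coupling at room temperature, sets out from 2 and 7 and comes back to the route at 8. Bromine–lithium exchange on 2 (n-BuLi, THF, −78 °C), B(OiPr)3 and aqueous acid give [4-(benzyloxy)-3,5-dimethoxyphenyl]boronic acid F7. F7 is coupled with 7 using Cu(OAc)2, pyridine and 4 Å molecular sieves in CH2Cl2 under air to give 8.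

Step 11. The product is an electron-rich catechol formed in the presence of an oxidant. Over-oxidation to the ortho-quinone and subsequent decomposition, or protodeboronation before oxidation, are the likely losses. The fallback caps the free hydroxyl first, sets out from 19 and comes back to the route at 21. MeI/K2CO3 in DMF converts 19 into its C4 methyl ether F8. Oxidation of F8 at boron (NaBO3·4H2O or H2O2/NaOH) gives F9, the monophenol whose ring E is 3-ethoxy-5-hydroxy-4-methoxyphenoxy and which is far less prone to oxidation than a catechol. BBr3 then converts F9 into 21.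

Step 12. The free dodecaphenol may be lost by air oxidation and irreversible adsorption during work-up and chromatography, and incomplete cleavage of the slower ethyl ether would leave partly alkylated material that is hard to remove from it. The fallback purifies at the stage of a stable derivative, sets out from 20 and comes back to the route at 21. After the BBr3 treatment the crude polyphenol is acetylated without isolation (Ac2O, pyridine) to the dodecaacetate F10. F10 is purified by chromatography, where partly alkylated by-products separate, and is then deacetylated under argon by acidic methanolysis (HCl in MeOH) to 21.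

Further compounds

F1 | step 10 | dodeca-O-methyl ether of 21 (ring E as 3,4,5-trimethoxyphenoxy) | COc1cc(OC)c(Oc2cc(OC)c(Oc3cc(OC)c(Oc4cc(OC)c(Oc5cc(OC)c(OC)c(OC)c5)c(OC)c4)c(OC)c3)c(OC)c2)c(OC)c1
F2 | step 9 | pentacarbonyl[(4-bromo-2,6-dimethoxyphenoxy)((Z)-2-ethoxyethenyl)carbene]chromium | COc1cc(Br)cc(OC)c1OC(/C=C\OCC)=[Cr](=C=O)(=C=O)(=C=O)(=C=O)=C=O
F3 | step 9 | 4-(4-bromo-2,6-dimethoxyphenoxy)-2-ethoxy-6-(4,4,5,5-tetramethyl-1,3,2-dioxaborolan-2-yl)phenol | COc1cc(Br)cc(OC)c1Oc1cc(B2OC(C)(C)C(C)(C)O2)c(O)c(OCC)c1
F4 | step 9 | 5-(4-bromo-2,6-dimethoxyphenoxy)-3-ethoxybenzene-1,2-diol | COc1cc(Br)cc(OC)c1Oc1cc(O)c(O)c(OCC)c1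
F5 | step 9 | 5-bromo-2-(3-ethoxy-4,5-dimethoxyphenoxy)-1,3-dimethoxybenzene | COc1cc(Br)cc(OC)c1Oc1cc(OC)c(OC)c(OCC)c1
F6 | step 9 | undeca-O-methyl mono-O-ethyl pentamer (ring E as 3-ethoxy-4,5-dimethoxyphenoxy) | COc1cc(OC)c(Oc2cc(OC)c(Oc3cc(OC)c(Oc4cc(OC)c(Oc5cc(OC)c(OC)c(OCC)c5)c(OC)c4)c(OC)c3)c(OC)c2)c(OC)c1
F7 | step 6 | [4-(benzyloxy)-3,5-dimethoxyphenyl]boronic acid | COc1cc(B(O)O)cc(OC)c1OCc1ccccc1
F8 | step 11 | C4 methyl ether of 19 (ring E as 3-ethoxy-4-methoxy-5-(4,4,5,5-tetramethyl-1,3,2-dioxaborolan-2-yl)phenoxy) | COc1cc(OC)c(Oc2cc(OC)c(Oc3cc(OC)c(Oc4cc(OC)c(Oc5cc(B6OC(C)(C)C(C)(C)O6)c(OC)c(OCC)c5)c(OC)c4)c(OC)c3)c(OC)c2)c(OC)c1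
F9 | step 11 | deca-O-methyl mono-O-ethyl pentamer with ring E as 3-ethoxy-5-hydroxy-4-methoxyphenoxy | COc1cc(OC)c(Oc2cc(OC)c(Oc3cc(OC)c(Oc4cc(OC)c(Oc5cc(O)c(OC)c(OCC)c5)c(OC)c4)c(OC)c3)c(OC)c2)c(OC)c1
F10 | step 12 | dodecaacetate of 21 | CC(=O)Oc1cc(OC(C)=O)c(Oc2cc(OC(C)=O)c(Oc3cc(OC(C)=O)c(Oc4cc(OC(C)=O)c(Oc5cc(OC(C)=O)c(OC(C)=O)c(OC(C)=O)c5)c(OC(C)=O)c4)c(OC(C)=O)c3)c(OC(C)=O)c2)c(OC(C)=O)c1
A1 | alternative 1 | decaformate of the target with benzyl ethers at both chain ends | O=COc1cc(OCc2ccccc2)cc(OC=O)c1Oc1cc(OC=O)c(Oc2cc(OC=O)c(Oc3cc(OC=O)c(Oc4cc(OC=O)c(OCc5ccccc5)c(OC=O)c4)c(OC=O)c3)c(OC=O)c2)c(OC=O)c1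
A2 | alternative 1 | decaformyl pentamer with benzyl ethers at both chain ends | O=Cc1cc(OCc2ccccc2)cc(C=O)c1Oc1cc(C=O)c(Oc2cc(C=O)c(Oc3cc(C=O)c(Oc4cc(C=O)c(OCc5ccccc5)c(C=O)c4)c(C=O)c3)c(C=O)c2)c(C=O)c1
A3 | alternative 2 | undeca-O-methyl pentamer with free hydroxyl at C4 of ring E | COc1cc(OC)c(Oc2cc(OC)c(Oc3cc(OC)c(Oc4cc(OC)c(Oc5cc(OC)c(O)c(OC)c5)c(OC)c4)c(OC)c3)c(OC)c2)c(OC)c1
A4 | alternative 2 | syringic acid (4-hydroxy-3,5-dimethoxybenzoic acid) | COc1cc(C(=O)O)cc(OC)c1O
A5 | alternative 3 | deca-O-methyl pentamer with free hydroxyls at C3 and C5 of ring C | COc1cc(OC)c(Oc2cc(OC)c(Oc3cc(O)c(Oc4cc(OC)c(Oc5cc(OC)c(OC)c(OC)c5)c(OC)c4)c(O)c3)c(OC)c2)c(OC)c1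
A6 | alternative 3 | 4-[2,6-dimethoxy-4-(2,4,6-trimethoxyphenoxy)phenoxy]-6-{[3,5-dimethoxy-4-(3,4,5-trimethoxyphenoxy)phenoxy]methyl}-2H-pyran-2-one | COc1cc(OC)c(Oc2cc(OC)c(Oc3cc(COc4cc(OC)c(Oc5cc(OC)c(OC)c(OC)c5)c(OC)c4)oc(=O)c3)c(OC)c2)c(OC)c1
A7 | alternative 3 | triacetic acid lactone (4-hydroxy-6-methyl-2H-pyran-2-one) | Cc1cc(O)cc(=O)o1
A8 | alternative 3 | 3,5-dimethoxy-4-(3,4,5-trimethoxyphenoxy)phenol (D–E phenol) | COc1cc(O)cc(OC)c1Oc1cc(OC)c(OC)c(OC)c1
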